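**Plan**

- Rings: upper unit A (benzo), C (pyran), B (pyrogallol); lower unit D (benzo), F (pyran), E (pyrogallol). The target is robinetinidol-(4α→2')-leucorobinetinidin.
- Cuts, in retrosynthetic order: lower C4–H (hydride to a ketone); four O–benzyl bonds; the interflavan bond C4 (ring C)–C2' (ring E); the C3–O and C4–O bonds (osmylation of a flav-3-ene); the O1–C2 bond (closure of ring C); the C2=C3 aldol bond of a chalcone.
- Enabling feature: O1 is the phenolic oxygen on C8a, ortho to C4a, and C2 is benzylic to ring B. With C3–C4 at the alkene level, O1–C8a–C4a–C4–C3–C2 is a 1-oxatriene (the vinyl ortho-quinone methide of ring A, stabilised by the C7 oxygen para to C4a). Ring C therefore closes by O1–C2 bond formation while ring A rearomatises, and the C3=C4 bond is left where the 3-OH and the C4–aryl bond are needed.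
- Forward: 1 + 2 → chalcone 3 → racemic allylic alcohol 4 → (via 5) enantioconvergent ring-C closure to flav-3-ene 6 → cis-diol 7 → Friedel–Crafts union with ring E of chiral-pool (+)-dihydrorobinetin 8 (rings D, E, F ready-made) → 9 → debenzylation to 10 → ketone reduction to target 11.
- Stereochemistry: upper C2 from the chiral phosphoramide counter-anion; upper C3 from osmylation anti to the C2 aryl; upper C4 from attack of ring E anti to the 3-OH; lower C2 and C3 from 8; lower C4 from axial hydride delivery.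

Key step: step 3

Assumption: (+)-dihydrorobinetin 8 is taken as the commercial natural (2R,3R) enantiomer, and of the two antipodes of the phosphoramide catalyst the one that leads to (S)-6 is used.

**Route**

Step 1
Reactants: 1 4'-benzyloxy-2'-hydroxyacetophenone; 2 3,4,5-tris(benzyloxy)benzaldehyde
Product: 3 (E)-1-[4-(benzyloxy)-2-hydroxyphenyl]-3-[3,4,5-tris(benzyloxy)phenyl]prop-2-en-1-one
Conditions: KOH (50% aq.), EtOH, rt
Reagents that add atoms: none
Why: Claisen–Schmidt (crossed aldol) condensation, in which the ketone enolate adds to the non-enolisable aldehyde and E1cB dehydration gives the (E)-enone; no stereocentre is formed.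

Step 2
Reactants: 3 (E)-2'-hydroxychalcone
Product: 4 rac-(E)-1-[4-(benzyloxy)-2-hydroxyphenyl]-3-[3,4,5-tris(benzyloxy)phenyl]prop-2-en-1-ol
Conditions: NaBH4, CeCl3·7H2O, MeOH–THF, −40 °C; pH 7 buffer work-up, used cold without purification
Reagents that add atoms: none
Why: Luche reduction, in which CeCl3-assisted 1,2-hydride delivery spares the C=C bond; the carbinol is formed racemic, which is irrelevant because its configuration is erased in step 3, and the neutral cold work-up should prevent premature cyclisation.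

Step 3
Reactants: 4 racemic allylic alcohol
Product: 6 (2S)-7-(benzyloxy)-2-[3,4,5-tris(benzyloxy)phenyl]-2H-chromene, via vinyl ortho-quinone methide 5 (not isolated)
Conditions: 3,3'-bis(2,4,6-triisopropylphenyl)-H8-BINOL N-triflylphosphoramide (5 mol%, enantiomer giving (S)-6), toluene, 4 Å MS, −78 °C
Reagents that add atoms: none
Why: The strong chiral acid ionises the carbinol, which ring A activates through its ortho-hydroxyl and para-benzyloxy groups, so that both enantiomers of 4 converge on one planar species, the O-protonated form of vinyl ortho-quinone methide 5 held as a contact ion pair with the chiral phosphoramide anion. In the s-cis, (Z)-configured oxatriene O1=C8a–C4a=C4–C3=C2 an oxa-6π electrocyclisation (equivalently a 6-endo-trig capture of the allyl-cation terminus C2 by O1) forms the O1–C2 bond, closes ring C and restores the aromaticity of ring A. The closest known reaction type is the chiral Brønsted acid-catalysed asymmetric allylic substitution of phenol-tethered allylic alcohols to 2H-chromenes through chiral contact ion pairs. The only new stereocentre, C2, is set by the catalyst, whose anion is hydrogen-bonded to O1–H and shields one face of the C2 terminus. The step needs O-attack at C2 rather than Friedel–Crafts closure of ring B onto C4 (indene formation) or intermolecular etherification, which the ortho-placed hydroxyl, the six-membered transition state and the gain of aromaticity secure. It also needs the catalysed path to outrun the racemic background and the product not to re-ionise, which the low temperature, the non-polar solvent and the molecular sieves are chosen to serve.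

Step 4
Reactants: 6 (S)-flav-3-ene
Product: 7 (2R,3S,4S)-7-(benzyloxy)-2-[3,4,5-tris(benzyloxy)phenyl]chromane-3,4-diol
Conditions: OsO4 (2 mol%), NMO, acetone–THF–H2O, 0 °C to rt
Reagents that add atoms: N-methylmorpholine N-oxide, C[N+]1([O-])CCOCC1; water, O (the net oxygen sources, transferred through catalytic osmium tetroxide, O=[Os](=O)(=O)=O)
Why: Upjohn cis-dihydroxylation, in which OsO4 adds suprafacially to the electron-rich C3=C4 bond from the face opposite to the C2 aryl group; this sets C3 (S, hydroxyl trans to the aryl) and C4 (S, cis to the 3-OH), the C4 hydroxyl serving only as the leaving group of step 5.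

Step 5
Reactants: 7 2,3-trans-3,4-cis-diol; 8 (+)-dihydrorobinetin [(2R,3R)-3,7-dihydroxy-2-(3,4,5-trihydroxyphenyl)chroman-4-one]
Product: 9 (2R,3R)-2-{2-[(2R,3S,4S)-7-(benzyloxy)-3-hydroxy-2-[3,4,5-tris(benzyloxy)phenyl]chroman-4-yl]-3,4,5-trihydroxyphenyl}-3,7-dihydroxychroman-4-one
Conditions: 8 (3 equiv), BF3·OEt2 (0.3 equiv), dioxane, rt, Ar
Reagents that add atoms: none
Why: Friedel–Crafts alkylation by a flavan-4-yl cation (the bond-forming mode of proanthocyanidin assembly), in which the acid ionises the C4 hydroxyl to a cation stabilised by O1 (ortho) and the 7-benzyloxy group (para); C2' of ring E of 8 (equivalent to C6' and para to a hydroxyl, ring D being deactivated by the C4 carbonyl) should attack from the face opposite to the C3 hydroxyl, which sets C4 as S (3,4-trans, all three ring-C substituents equatorial).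

Step 6
Reactants: 9 tetra-O-benzyl biflavonoid ketone
Product: 10 (2R,3R)-2-{2-[(2R,3S,4S)-3,7-dihydroxy-2-(3,4,5-trihydroxyphenyl)chroman-4-yl]-3,4,5-trihydroxyphenyl}-3,7-dihydroxychroman-4-one
Conditions: H2 (1 atm), Pd(OH)2/C, THF–MeOH, rt
Reagents that add atoms: none
Why: Catalytic hydrogenolysis of the four aryl benzyl ethers; the cyclic benzylic O1–C2 bonds, the diarylmethine C4 and the para-hydroxylated aryl ketone are expected to survive under neutral conditions at 1 atm, and no stereocentre is touched.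

Step 7
Reactants: 10 robinetinidol-(4α→2')-dihydrorobinetin
Product: 11 (2R,3S,4R)-2-{2-[(2R,3S,4S)-3,7-dihydroxy-2-(3,4,5-trihydroxyphenyl)chroman-4-yl]-3,4,5-trihydroxyphenyl}chromane-3,4,7-triol
Conditions: NaBH4, EtOH (degassed), 0 °C, N2; AcOH to pH 6; Sephadex LH-20 (EtOH)
Reagents that add atoms: none
Why: Borohydride reduction of the 2,3-trans-dihydroflavonol carbonyl, in which axial hydride attack on the half-chair ring F (2-aryl and 3-OH equatorial) should give the equatorial C4 alcohol (4R, 3,4-trans), as is usual for 2,3-trans-dihydroflavonols; the product is kept away from acid because a 7-hydroxyflavan-4-ol ionises easily.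

**Compound list**

1 | 1-[4-(benzyloxy)-2-hydroxyphenyl]ethan-1-one | CC(=O)c1ccc(OCc2ccccc2)cc1O | starting material
2 | 3,4,5-tris(benzyloxy)benzaldehyde | O=Cc1cc(OCc2ccccc2)c(OCc2ccccc2)c(OCc2ccccc2)c1 | starting material
3 | (E)-1-[4-(benzyloxy)-2-hydroxyphenyl]-3-[3,4,5-tris(benzyloxy)phenyl]prop-2-en-1-one | O=C(/C=C/c1cc(OCc2ccccc2)c(OCc2ccccc2)c(OCc2ccccc2)c1)c1ccc(OCc2ccccc2)cc1O | intermediate
4 | rac-(E)-1-[4-(benzyloxy)-2-hydroxyphenyl]-3-[3,4,5-tris(benzyloxy)phenyl]prop-2-en-1-ol | OC(/C=C/c1cc(OCc2ccccc2)c(OCc2ccccc2)c(OCc2ccccc2)c1)c1ccc(OCc2ccccc2)cc1O | intermediate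
5 | (6Z)-3-(benzyloxy)-6-{(E)-3-[3,4,5-tris(benzyloxy)phenyl]prop-2-en-1-ylidene}cyclohexa-2,4-dien-1-one (vinyl ortho-quinone methide of ring A; present as its O-protonated ion pair) | O=C1C=C(OCc2ccccc2)C=C/C1=C/C=C/c1cc(OCc2ccccc2)c(OCc2ccccc2)c(OCc2ccccc2)c1 | intermediate (not isolated)
6 | (2S)-7-(benzyloxy)-2-[3,4,5-tris(benzyloxy)phenyl]-2H-chromene | C(c1ccccc1)Oc1ccc2c(c1)O[C@H](c1cc(OCc3ccccc3)c(OCc3ccccc3)c(OCc3ccccc3)c1)C=C2 | intermediate
7 | (2R,3S,4S)-7-(benzyloxy)-2-[3,4,5-tris(benzyloxy)phenyl]chromane-3,4-diol (2,3-trans-3,4-cis) | C(c1ccccc1)Oc1ccc2c(c1)O[C@H](c1cc(OCc3ccccc3)c(OCc3ccccc3)c(OCc3ccccc3)c1)[C@@H](O)[C@H]2O | intermediate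
8 | (+)-dihydrorobinetin, (2R,3R)-3,7-dihydroxy-2-(3,4,5-trihydroxyphenyl)chroman-4-one | Oc1cc(cc(O)c1O)[C@H]1Oc2cc(O)ccc2C(=O)[C@@H]1O | starting material
9 | (2R,3R)-2-{2-[(2R,3S,4S)-7-(benzyloxy)-3-hydroxy-2-[3,4,5-tris(benzyloxy)phenyl]chroman-4-yl]-3,4,5-trihydroxyphenyl}-3,7-dihydroxychroman-4-one | C(c1ccccc1)Oc1ccc2c(c1)O[C@H](c1cc(OCc3ccccc3)c(OCc3ccccc3)c(OCc3ccccc3)c1)[C@@H](O)[C@@H]2c1c([C@H]2Oc3cc(O)ccc3C(=O)[C@@H]2O)cc(O)c(O)c1O | intermediate
10 | (2R,3R)-2-{2-[(2R,3S,4S)-3,7-dihydroxy-2-(3,4,5-trihydroxyphenyl)chroman-4-yl]-3,4,5-trihydroxyphenyl}-3,7-dihydroxychroman-4-one | Oc1ccc2c(c1)O[C@H](c1cc(O)c(O)c(O)c1)[C@@H](O)[C@@H]2c1c([C@H]2Oc3cc(O)ccc3C(=O)[C@@H]2O)cc(O)c(O)c1O | intermediate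
11 | (2R,3S,4R)-2-{2-[(2R,3S,4S)-3,7-dihydroxy-2-(3,4,5-trihydroxyphenyl)chroman-4-yl]-3,4,5-trihydroxyphenyl}chromane-3,4,7-triol | Oc1ccc2c(c1)O[C@H](c1cc(O)c(O)c(O)c1)[C@@H](O)[C@@H]2c1c([C@H]2Oc3cc(O)ccc3[C@@H](O)[C@@H]2O)cc(O)c(O)c1O | target

**Step count**

Total steps: 7. Longest linear sequence: 7 (from 1 and 2 to 11; 8 enters at step 5).

**Steps most likely to fail**

1. Step 3. The risks are incomplete face discrimination in the ion pair, racemic background cyclisation of the very labile alcohol, and re-ionisation of the product at C2 with loss of enantiopurity. The fallback sets out from 3 and comes back at 9; it keeps the O1–C2 closure but makes it a stereospecific epoxide opening. The phenol of 3 is protected (MOMCl, iPr2NEt, CH2Cl2) to give (E)-1-[4-(benzyloxy)-2-(methoxymethoxy)phenyl]-3-[3,4,5-tris(benzyloxy)phenyl]prop-2-en-1-one F1. Juliá–Colonna epoxidation (poly-L-leucine, urea–H2O2, DBU, THF) should give the (αR,βS)-epoxy ketone F2. HCl in MeOH–THF removes the MOM group, and the freed phenol opens the oxirane at the benzylic carbon (6-endo, inversion) to give (2R,3R)-7-(benzyloxy)-3-hydroxy-2-[3,4,5-tris(benzyloxy)phenyl]chroman-4-one F3. NaBH4 (MeOH–THF, 0 °C) gives the (2R,3S,4R)-3,4-trans-diol F4, which forms the same C4 cation as 7 under the conditions of step 5 and so gives 9.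

2. Step 5. The risks are O-alkylation or oligomerisation in place of C-alkylation, attack at ring D, and poor facial selectivity in the capture of the free cation. The fallback sets out from 6 and comes back at 9; it replaces cation capture by a stereospecific anti epoxide opening. Dimethyldioxirane (acetone, −40 °C) should epoxidise 6 anti to the C2 aryl group to give (2R,3S,4S)-7-(benzyloxy)-3,4-epoxy-2-[3,4,5-tris(benzyloxy)phenyl]chromane F5. This is opened at C4 with inversion by ring E of 8 in hexafluoroisopropanol–CH2Cl2 at low temperature, giving 9 with the 3,4-trans relation fixed by the opening.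

3. Step 4. The risks are osmylation on the wrong face, over-oxidation of the electron-rich diol, and racemisation of the chromene before it is consumed. The fallback sets out from 6 and comes back at 9; it separates the two oxygenations. Hydroboration–oxidation (BH3·SMe2, THF, 0 °C; then NaBO3, H2O) anti to the C2 aryl group should give (2R,3S)-7-(benzyloxy)-2-[3,4,5-tris(benzyloxy)phenyl]chroman-3-ol F6. Benzylic oxidation with DDQ in CH2Cl2–MeOH should then give (2R,3S,4S)-7-(benzyloxy)-4-methoxy-2-[3,4,5-tris(benzyloxy)phenyl]chroman-3-ol F7, which ionises at C4 under the conditions of step 5 and is captured by 8 to give 9.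

**Further compounds**

F1 | step 3 | (E)-1-[4-(benzyloxy)-2-(methoxymethoxy)phenyl]-3-[3,4,5-tris(benzyloxy)phenyl]prop-2-en-1-one | COCOc1cc(OCc2ccccc2)ccc1C(=O)/C=C/c1cc(OCc2ccccc2)c(OCc2ccccc2)c(OCc2ccccc2)c1
F2 | step 3 | [4-(benzyloxy)-2-(methoxymethoxy)phenyl]{(2R,3S)-3-[3,4,5-tris(benzyloxy)phenyl]oxiran-2-yl}methanone | COCOc1cc(OCc2ccccc2)ccc1C(=O)[C@@H]1O[C@H]1c1cc(OCc2ccccc2)c(OCc2ccccc2)c(OCc2ccccc2)c1
F3 | step 3 | (2R,3R)-7-(benzyloxy)-3-hydroxy-2-[3,4,5-tris(benzyloxy)phenyl]chroman-4-one | C(c1ccccc1)Oc1ccc2c(c1)O[C@H](c1cc(OCc3ccccc3)c(OCc3ccccc3)c(OCc3ccccc3)c1)[C@@H](O)C2=O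
F4 | step 3 | (2R,3S,4R)-7-(benzyloxy)-2-[3,4,5-tris(benzyloxy)phenyl]chromane-3,4-diol | C(c1ccccc1)Oc1ccc2c(c1)O[C@H](c1cc(OCc3ccccc3)c(OCc3ccccc3)c(OCc3ccccc3)c1)[C@@H](O)[C@@H]2O
F5 | step 5 | (2R,3S,4S)-7-(benzyloxy)-3,4-epoxy-2-[3,4,5-tris(benzyloxy)phenyl]chromane | C(c1ccccc1)Oc1ccc2c(c1)O[C@H](c1cc(OCc3ccccc3)c(OCc3ccccc3)c(OCc3ccccc3)c1)[C@H]1O[C@H]12
F6 | step 4 | (2R,3S)-7-(benzyloxy)-2-[3,4,5-tris(benzyloxy)phenyl]chroman-3-ol | C(c1ccccc1)Oc1ccc2c(c1)O[C@H](c1cc(OCc3ccccc3)c(OCc3ccccc3)c(OCc3ccccc3)c1)[C@@H](O)C2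
F7 | step 4 | (2R,3S,4S)-7-(benzyloxy)-4-methoxy-2-[3,4,5-tris(benzyloxy)phenyl]chroman-3-ol | C(c1ccccc1)Oc1ccc2c(c1)O[C@H](c1cc(OCc3ccccc3)c(OCc3ccccc3)c(OCc3ccccc3)c1)[C@@H](O)[C@H]2OC
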